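I follow the inverse of G's fraction of the charge, g, rather than g itself, since that is the form in which this flask's slow loss becomes a straight line.

| flask | Z | L | remark | time |
|---|---|---|---|---|
| Saturday's | 10 mM | 3 mM | the very flask that is asked about, followed so far |  |
| Sunday's | 6.7 mM | 3 mM | run made earlier |  |
| flask | 10 mM | 3.00 mM |  | 8.0 d |

| run | time / d | G / % | E / % |
|---|---|---|---|
| Saturday's | 0.250 | 60.2 | 2.9 |
| Saturday's | 0.625 | 58.7 | 2.1 |
| Saturday's | 1.25 | 57.5 | 2.5 |
| Saturday's | 3.00 | 55.4 | 2.9 |
| Sunday's | 1.25 | 47.5 | 2.8 |
| Sunday's | 3.00 | 46.0 | 2.4 |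
| Sunday's | 4.00 | 44.8 | 1.6 |
| Sunday's | 6.00 | 43.7 | 2.1 |

(standard deviation of a reading: 0.5 percentage points)

1. share of G in G plus E at 80 s
2. share of G in G plus E at 8.0 d
3. which of G and E there is more of at 8.0 d



1. Read as a first-order loss, G goes at 0.0302 /d in Saturday's run and at 0.0176 /d in Sunday's, so the loss is faster with the bigger charge, and I take it as second-order, the rate of fall of g being a constant times g times g.

2. Integrated, the inverse of g rises in a straight line, and Saturday's first and last readings give 0.0523 /d for the climb, the rise per day of the inverse of G's fraction of the charge; Sunday's climb, read the same way, is 0.0385 /d, which is 0.736 of Saturday's where the charges stand at 0.670.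

3. Carrying Saturday's climb from the last reading to 8.0 d puts G at 48.4 % of the charge in this flask, and Saturday's summed readings give a share of 95.7 %, so G leads.

4. I give no number for 80 s, which lies 270 times earlier than the first reading.

5. Your hunch, the forecast, says 95.5 % at 80 s and 95.2 % at 8.0 d, a little below my share, with G ahead, and calls the early value “an extrapolation well before the first reading”.

The flask gives 18.3 % at 80 s, reaches equal G and E at 0.00410 d, and at 8.0 d stands at 96.4 %, with G at 47.7 % against my 48.4 % and E at 1.76 %.

    Z ⇌ E (K = 1.04, k = 1.18 /min)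
    E ⇌ G (K = 27.0, k = 0.0164 /min)
    G ⇌ Z (k = 0.00398 /min)
    Z ⇌ J (K = 0.400, k = 0.0650 /min)
    2 Z → Q (k = 1.66 /M/min)
    Z + L → D (k = 25.6 /M/min)

The neighbouring flask with 1.8 mM of L has the same Z charge, so I keep the climb, but its L is 18.0 % of the Z charge, so I add the difference of 12.0 % to Saturday's first G reading and climb to 8.0 d, which gives 55.8 %. At that time this neighbouring flask holds G at 54.1 %, Q at 23.2 % and D at 18.0 %.

The earlier runs and the new flask are simulated on assumed constants, and the scatter is random.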